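The runs were computed from invented constants; noise was put on by code.

Read no slow chemistry into the flattening of the gamma run: between 2.50 min and 4.00 min the target gains just 0.7 percentage points, but a curve can also flatten when a charge is being used up, so count turnovers before trusting it.

| flask | substrate | reagent | remark | time |
|---|---|---|---|---|
| gamma | 0.80 M | 1.8 M | run made earlier |  |
| flask | 0.80 M | 1.20 M |  | 40 min |

gamma run (percent of the substrate charged)

| time / min | target / % | intermediate D / % |
|---|---|---|
| 0.333 | 1.2 | 0.9 |
| 0.500 | 3.2 | 2.3 |
| 0.833 | 5.2 | 4.3 |
| 1.33 | 7.1 | 8.6 |
| 2.50 | 8.8 | 14.7 |
| 4.00 | 9.5 | 18.1 |

(scatter of a reading: 0.3 percentage points)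



* amount of target at 40 min, in percent of the substrate charged
* amount of intermediate D at 40 min, in percent of the substrate charged

Apply the bench rule first: reagent charged above the substrate counts as excess, so the gamma curve carries over to the flask and its last readings stand as the answer, 9.5 % target and 18.1 % intermediate D. Then find its border. Both curves lag at the start, so assume, as my own reckoning, two reagent-consuming steps per substrate:

[reagent] / (two × [substrate]) = 75.0 % in the flask, 112 % in gamma

Call this the served share, the fraction of the substrate charged that the reagent can carry through both steps. Gamma's share is more than the whole charge and the flask's is less, which would make reagent the limiting reagent in the flask, so scale the gamma readings by the share: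

target: 75.0 % × 9.5 % = 7.12 %

intermediate D: 75.0 % × 18.1 % = 13.6 %

Take both as low, since the gamma readings were still rising at the last one, the target standing higher there than at the reading before. The forecast gives 15 % target and 17 % intermediate D, holding that “Lower reagent reduces the amounts somewhat but gives more time”, and my target is less than its figure.

The flask gives 7.88 % target and 15.6 % intermediate D.

    intermediate B ⇌ intermediate E (K = 0.921, k = 0.0279 /s)
    substrate + reagent → intermediate A (k = 0.0138 /M/s)
    reagent + intermediate A → intermediate B (k = 0.0293 /M/s)
    intermediate C ⇌ target (K = 0.581, k = 0.0737 /s)
    intermediate B ⇌ intermediate C (K = 0.955, k = 1.25 /s)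
    intermediate B ⇌ intermediate D (K = 1.10, k = 0.0188 /s)
    reagent + target → over-reaction product (k = 0.00471 /M/s)

With a served share of 75.0 %, the flask holds 0 % of its reagent at 40.0 min while 19.0 % of the substrate remains. The wearing away of reagent is the main reason that this substrate stays unconverted: the run with reagent held converts 100 % of the substrate, against 81.0 % in the flask. The neighbour flask with 0.72 M of reagent has a served share of 45.0 %, which on the last gamma reading gives 4.28 % target, and it stands at 3.98 %.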